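**Plan**
Retrosynthesis: the C1 carbonyl is taken back to CH2, then the C1–C7a bond of the five-membered ring is cut so that C1, C2 and C3 fold into a cyclopropene with C3 as its sp3 carbon. Next the C2–aryl bond to ring B is cut, then the diaryl ether C–O bond on the ring A side, and last the cyclopropene is taken back to a 1,1-diarylethene (plus CBr2) and that to an aryl ketone plus an aryllithium.
Enabling feature: C3 of the indenone is bonded to two arene carbons (C3a of the benzo ring and C1 of the orcinol ring), and of the four ring positions ortho to C3 only C7a carries hydrogen, the other three carry oxygen. C3 can therefore be the gem-diaryl carbon of a 3,3-diarylcyclopropene, and the ring-opened vinylcarbenoid can close only onto C7a.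
Forward order: the four benzene rings are bought; the ring A–O–ring B ether is made by nucleophilic aromatic substitution; the three-membered ring is built (ethene, dibromocyclopropane, cyclopropene) and joined to ring B by C–H arylation. The three-membered ring is then expanded by two atoms to the five-membered ring of a 1H-indene, CH2 is oxidised to C=O, and five methoxymethyl ethers are removed.
Stereochemistry: the target has no stereocentre; the stereocentres of 6, 8, 9, 21 and 23 are racemic and are all destroyed on the way.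

Key step: step 15

Remark: the aryl–indenone bonds of the target are taken to rotate freely (no stereocontrol is planned), and methyl 2,6-difluoro-4-methylbenzoate is taken as a purchasable building block.

**Route**

Step 1
Reactants: 1 paeonol (1-(2-hydroxy-4-methoxyphenyl)ethanone)
Product: 2 ketone 1-[4-methoxy-2-(methoxymethoxy)phenyl]ethanone
Conditions: NaH, DMF, 0 °C; MOMCl, 0 °C to rt
Reagents that add atoms: chloromethyl methyl ether, COCCl
Why: Williamson-type O-alkylation of the sodium phenoxide gives the methoxymethyl ether and leaves the ketone untouched.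

Step 2
Reactants: 3 orcinol (5-methylbenzene-1,3-diol)
Product: 4 orcinol bis(methoxymethyl) ether (1,3-bis(methoxymethoxy)-5-methylbenzene)
Conditions: NaH, DMF, 0 °C; MOMCl, 0 °C to rt
Reagents that add atoms: chloromethyl methyl ether, COCCl
Why: double Williamson-type O-alkylation of the bis-phenoxide should give the bis(methoxymethyl) ether.

Step 3
Reactants: 4 orcinol bis(methoxymethyl) ether; 2 ketone 1-[4-methoxy-2-(methoxymethoxy)phenyl]ethanone
Product: 6 carbinol 1-[2,6-bis(methoxymethoxy)-4-methylphenyl]-1-[4-methoxy-2-(methoxymethoxy)phenyl]ethanol (racemic), via aryllithium 5 (not isolated)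
Conditions: n-BuLi, THF, 0 °C; then 2 premixed with LaCl3·2LiCl, THF, −78 °C to 0 °C; H2O
Reagents that add atoms: none
Why: directed ortho-metalation takes place at the carbon between the two methoxymethoxy groups and the aryllithium adds 1,2 to the ketone, the oxophilic lanthanum salt holding back enolisation; the carbinol stereocentre is racemic and disappears in step 4.

Step 4
Reactants: 6 carbinol 1-[2,6-bis(methoxymethoxy)-4-methylphenyl]-1-[4-methoxy-2-(methoxymethoxy)phenyl]ethanol
Product: 7 diarylethene 2-{1-[4-methoxy-2-(methoxymethoxy)phenyl]ethenyl}-1,3-bis(methoxymethoxy)-5-methylbenzene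
Conditions: methyl N-(triethylammoniosulfonyl)carbamate (Burgess reagent), toluene, 60 °C
Reagents that add atoms: none
Why: Burgess dehydration of the tertiary, doubly benzylic alcohol can only give the 1,1-diarylethene because the methyl group carries the only β-hydrogens, and the non-acidic conditions spare the methoxymethyl ethers.

Step 5
Reactants: 7 diarylethene 2-{1-[4-methoxy-2-(methoxymethoxy)phenyl]ethenyl}-1,3-bis(methoxymethoxy)-5-methylbenzene
Product: 8 dibromocyclopropane 2-{2,2-dibromo-1-[4-methoxy-2-(methoxymethoxy)phenyl]cyclopropyl}-1,3-bis(methoxymethoxy)-5-methylbenzene (racemic)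
Conditions: CHBr3, 50% aq. NaOH, BnEt3NCl (cat.), CH2Cl2, rt
Reagents that add atoms: bromoform, BrC(Br)Br
Why: dibromocarbene generated under phase-transfer conditions adds in a [2+1] cycloaddition to the electron-rich 1,1-disubstituted alkene; the quaternary stereocentre is racemic.

Step 6
Reactants: 8 dibromocyclopropane 2-{2,2-dibromo-1-[4-methoxy-2-(methoxymethoxy)phenyl]cyclopropyl}-1,3-bis(methoxymethoxy)-5-methylbenzene
Product: 9 bromocyclopropane 2-{2-bromo-1-[4-methoxy-2-(methoxymethoxy)phenyl]cyclopropyl}-1,3-bis(methoxymethoxy)-5-methylbenzene (racemic mixture of both diastereomers)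
Conditions: EtMgBr (1.2 equiv), Ti(OiPr)4 (5 mol %), Et2O, rt
Reagents that add atoms: none
Why: titanium-catalysed hydrodebromination of a gem-dibromocyclopropane by the Grignard reagent should stop at the monobromide with a small excess of reagent; the diastereomer mixture is of no consequence because both stereocentres vanish in step 7.

Step 7
Reactants: 9 bromocyclopropane 2-{2-bromo-1-[4-methoxy-2-(methoxymethoxy)phenyl]cyclopropyl}-1,3-bis(methoxymethoxy)-5-methylbenzene
Product: 10 cyclopropene 2-{1-[4-methoxy-2-(methoxymethoxy)phenyl]cycloprop-2-en-1-yl}-1,3-bis(methoxymethoxy)-5-methylbenzene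
Conditions: KOtBu, DMSO, rt
Reagents that add atoms: none
Why: base-induced 1,2-dehydrobromination of a bromocyclopropane is the standard entry to 3,3-disubstituted cyclopropenes, and the lack of allylic hydrogens prevents isomerisation of the strained alkene.

Step 8
Reactants: 11 2-hydroxy-4-methoxybenzaldehyde
Product: 12 aldehyde 4-methoxy-2-(methoxymethoxy)benzaldehyde
Conditions: NaH, DMF, 0 °C; MOMCl, 0 °C to rt
Reagents that add atoms: chloromethyl methyl ether, COCCl
Why: Williamson-type O-alkylation of the phenoxide gives the methoxymethyl ether.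

Step 9
Reactants: 12 aldehyde 4-methoxy-2-(methoxymethoxy)benzaldehyde
Product: 14 phenol 4-methoxy-2-(methoxymethoxy)phenol, via aryl formate 13 (not isolated)
Conditions: mCPBA, NaHCO3, CH2Cl2, 0 °C to rt; then K2CO3 (cat.), MeOH, rt
Reagents that add atoms: 3-chloroperoxybenzoic acid, OOC(=O)c1cccc(Cl)c1
Why: Baeyer–Villiger oxidation of the ortho,para-dioxygenated benzaldehyde proceeds with aryl migration (Dakin-type) to the aryl formate, which is cleaved by methanolysis.

Step 10
Reactants: 14 phenol 4-methoxy-2-(methoxymethoxy)phenol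
Product: 15 iodophenol 2-iodo-4-methoxy-6-(methoxymethoxy)phenol
Conditions: I2 (1.0 equiv), NaHCO3, THF/H2O, 0 °C
Reagents that add atoms: iodine, II
Why: electrophilic aromatic iodination through the phenoxide, whose para position and one ortho position are blocked, so that only C6 is open to ortho/para attack.

Step 11
Reactants: 15 iodophenol 2-iodo-4-methoxy-6-(methoxymethoxy)phenol; 16 methyl 2,6-difluoro-4-methylbenzoate
Product: 17 fluoro diaryl ether methyl 2-fluoro-6-[2-iodo-4-methoxy-6-(methoxymethoxy)phenoxy]-4-methylbenzoate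
Conditions: Cs2CO3, DMSO, 90 °C (16 in excess)
Reagents that add atoms: none
Why: nucleophilic aromatic substitution (addition–elimination) of a fluoride ortho to the ester; the second fluorine is less activated once the donor aryloxy group is in place, so the reaction should stop after one substitution.

Step 12
Reactants: 17 fluoro diaryl ether methyl 2-fluoro-6-[2-iodo-4-methoxy-6-(methoxymethoxy)phenoxy]-4-methylbenzoate
Product: 19 salicylate methyl 2-hydroxy-6-[2-iodo-4-methoxy-6-(methoxymethoxy)phenoxy]-4-methylbenzoate, via O-aryl acetohydroxamate 18 (not isolated)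
Conditions: acetohydroxamic acid, K2CO3, DMSO, 80 °C
Reagents that add atoms: acetohydroxamic acid, CC(=O)NO
Why: nucleophilic aromatic substitution of the remaining ester-activated fluoride by the hydroxamate oxygen, then Lossen-type fragmentation of the O-aryl hydroxamate under the basic conditions, releases the phenoxide (hydroxide-surrogate hydroxylation that spares the methyl ester and the aryl iodide).

Step 13
Reactants: 19 salicylate methyl 2-hydroxy-6-[2-iodo-4-methoxy-6-(methoxymethoxy)phenoxy]-4-methylbenzoate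
Product: 20 aryl iodide methyl 2-[2-iodo-4-methoxy-6-(methoxymethoxy)phenoxy]-6-(methoxymethoxy)-4-methylbenzoate
Conditions: NaH, DMF, 0 °C; MOMCl, 0 °C to rt
Reagents that add atoms: chloromethyl methyl ether, COCCl
Why: Williamson-type O-alkylation of the salicylate phenoxide gives the methoxymethyl ether, so that no free phenol meets the carbenoid of step 15.

Step 14
Reactants: 10 cyclopropene 2-{1-[4-methoxy-2-(methoxymethoxy)phenyl]cycloprop-2-en-1-yl}-1,3-bis(methoxymethoxy)-5-methylbenzene; 20 aryl iodide methyl 2-[2-iodo-4-methoxy-6-(methoxymethoxy)phenoxy]-6-(methoxymethoxy)-4-methylbenzoate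
Product: 21 arylcyclopropene methyl 2-{2-[3-[2,6-bis(methoxymethoxy)-4-methylphenyl]-3-[4-methoxy-2-(methoxymethoxy)phenyl]cycloprop-1-en-1-yl]-4-methoxy-6-(methoxymethoxy)phenoxy}-6-(methoxymethoxy)-4-methylbenzoate (racemic)
Conditions: Pd(OAc)2 (5 mol %), K2CO3, DMF, 30 °C (10 in slight excess)
Reagents that add atoms: none
Why: palladium-catalysed direct C–H arylation of a 3,3-disubstituted cyclopropene with an aryl iodide under ligand-free conditions keeps the three-membered ring; the two vinylic positions of 10 are equivalent, so one monoarylation product should form.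

Step 15
Reactants: 21 arylcyclopropene methyl 2-{2-[3-[2,6-bis(methoxymethoxy)-4-methylphenyl]-3-[4-methoxy-2-(methoxymethoxy)phenyl]cycloprop-1-en-1-yl]-4-methoxy-6-(methoxymethoxy)phenoxy}-6-(methoxymethoxy)-4-methylbenzoate
Product: 22 indene methyl 2-{2-[3-[2,6-bis(methoxymethoxy)-4-methylphenyl]-6-methoxy-4-(methoxymethoxy)-1H-inden-2-yl]-4-methoxy-6-(methoxymethoxy)phenoxy}-6-(methoxymethoxy)-4-methylbenzoate
Conditions: Rh2(O2CC3F7)4 (2 mol %), CH2Cl2 (0.01 M), 25 °C
Reagents that add atoms: none
Why: The electrophilic divalent rhodium carboxylate adds to the unsubstituted vinylic carbon of the strained cyclopropene so that positive charge develops on the aryl-bearing carbon, and the cyclopropyl cation opens by cleavage of the CH–C(aryl)2 σ-bond to a rhodium vinylcarbenoid whose second resonance form is a diaryl-stabilised allyl cation. The carbenoid carbon then bonds to the free ortho carbon of the 4-methoxy-2-(methoxymethoxy)phenyl ring, and proton loss with protodemetalation gives the 1H-indene and returns the catalyst. The closest known reaction type is the rearrangement of 3-arylcyclopropenes to indenes through vinylcarbenes, which runs thermally, photochemically, with acid or with divalent rhodium carboxylates. The five-membered ring closes by a Nazarov-like 4π-electrocyclic closure of the aryl-substituted allyl cation or vinylcarbenoid, in effect an intramolecular Friedel–Crafts alkylation. No stereocentre is formed and the one in 21 is destroyed. The step needs first cleavage of the σ-bond to the CH carbon and not to the aryl-bearing carbon, secured by Markovnikov attack of the metal at the less hindered CH that puts the cation next to the ring B aryl group, and second closure at one position only, secured because three of the four ortho positions of the two geminal aryl groups carry methoxymethoxy groups.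

Step 16
Reactants: 22 indene methyl 2-{2-[3-[2,6-bis(methoxymethoxy)-4-methylphenyl]-6-methoxy-4-(methoxymethoxy)-1H-inden-2-yl]-4-methoxy-6-(methoxymethoxy)phenoxy}-6-(methoxymethoxy)-4-methylbenzoate
Product: 24 indenone methyl 2-{2-[3-[2,6-bis(methoxymethoxy)-4-methylphenyl]-6-methoxy-4-(methoxymethoxy)-1-oxo-1H-inden-2-yl]-4-methoxy-6-(methoxymethoxy)phenoxy}-6-(methoxymethoxy)-4-methylbenzoate, via indenyl hydroperoxide 23 (not isolated)
Conditions: O2 (1 atm), Cs2CO3, DMSO, 25 °C
Reagents that add atoms: dioxygen, O=O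
Why: base-mediated autoxidation of the doubly activated (benzylic and allylic) CH2 group: the indenyl anion should trap dioxygen at the unhindered C1, and the secondary hydroperoxide loses water to the ketone (Kornblum–DeLaMare fragmentation).

Step 17
Reactants: 24 indenone methyl 2-{2-[3-[2,6-bis(methoxymethoxy)-4-methylphenyl]-6-methoxy-4-(methoxymethoxy)-1-oxo-1H-inden-2-yl]-4-methoxy-6-(methoxymethoxy)phenoxy}-6-(methoxymethoxy)-4-methylbenzoate
Product: 25 ascomindone B (methyl 2-{2-[3-(2,6-dihydroxy-4-methylphenyl)-4-hydroxy-6-methoxy-1-oxo-1H-inden-2-yl]-6-hydroxy-4-methoxyphenoxy}-6-hydroxy-4-methylbenzoate)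
Conditions: HCl (1.25 M in MeOH), THF, 40 °C
Reagents that add atoms: none
Why: acid-catalysed acetal exchange with methanol should cleave all five methoxymethyl ethers, while the methyl ester (in methanol), the two aryl methyl ethers and the indenone are stable.

**Compound list**
1 | paeonol, 1-(2-hydroxy-4-methoxyphenyl)ethanone | CC(=O)c1ccc(OC)cc1O | starting material
2 | 1-[4-methoxy-2-(methoxymethoxy)phenyl]ethanone | CC(=O)c1ccc(OC)cc1OCOC | intermediate
3 | orcinol, 5-methylbenzene-1,3-diol | Cc1cc(O)cc(O)c1 | starting material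
4 | 1,3-bis(methoxymethoxy)-5-methylbenzene | Cc1cc(OCOC)cc(OCOC)c1 | intermediate
5 | [2,6-bis(methoxymethoxy)-4-methylphenyl]lithium (formed in the flask) | [Li]c1c(OCOC)cc(C)cc1OCOC | intermediate
6 | 1-[2,6-bis(methoxymethoxy)-4-methylphenyl]-1-[4-methoxy-2-(methoxymethoxy)phenyl]ethanol (racemic) | CC(O)(c1ccc(OC)cc1OCOC)c1c(OCOC)cc(C)cc1OCOC | intermediate
7 | 2-{1-[4-methoxy-2-(methoxymethoxy)phenyl]ethenyl}-1,3-bis(methoxymethoxy)-5-methylbenzene | C=C(c1ccc(OC)cc1OCOC)c1c(OCOC)cc(C)cc1OCOC | intermediate
8 | 2-{2,2-dibromo-1-[4-methoxy-2-(methoxymethoxy)phenyl]cyclopropyl}-1,3-bis(methoxymethoxy)-5-methylbenzene (racemic) | BrC1(Br)CC1(c1ccc(OC)cc1OCOC)c1c(OCOC)cc(C)cc1OCOC | intermediate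
9 | 2-{2-bromo-1-[4-methoxy-2-(methoxymethoxy)phenyl]cyclopropyl}-1,3-bis(methoxymethoxy)-5-methylbenzene (racemic, both diastereomers) | BrC1CC1(c1ccc(OC)cc1OCOC)c1c(OCOC)cc(C)cc1OCOC | intermediate
10 | 2-{1-[4-methoxy-2-(methoxymethoxy)phenyl]cycloprop-2-en-1-yl}-1,3-bis(methoxymethoxy)-5-methylbenzene | C1=CC1(c1ccc(OC)cc1OCOC)c1c(OCOC)cc(C)cc1OCOC | intermediate
11 | 2-hydroxy-4-methoxybenzaldehyde | O=Cc1ccc(OC)cc1O | starting material
12 | 4-methoxy-2-(methoxymethoxy)benzaldehyde | O=Cc1ccc(OC)cc1OCOC | intermediate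
13 | 4-methoxy-2-(methoxymethoxy)phenyl formate (formed in the flask) | O=COc1ccc(OC)cc1OCOC | intermediate
14 | 4-methoxy-2-(methoxymethoxy)phenol | Oc1ccc(OC)cc1OCOC | intermediate
15 | 2-iodo-4-methoxy-6-(methoxymethoxy)phenol | Oc1c(I)cc(OC)cc1OCOC | intermediate
16 | methyl 2,6-difluoro-4-methylbenzoate | COC(=O)c1c(F)cc(C)cc1F | starting material
17 | methyl 2-fluoro-6-[2-iodo-4-methoxy-6-(methoxymethoxy)phenoxy]-4-methylbenzoate | COC(=O)c1c(F)cc(C)cc1Oc1c(I)cc(OC)cc1OCOC | intermediate
18 | methyl 2-(acetamidooxy)-6-[2-iodo-4-methoxy-6-(methoxymethoxy)phenoxy]-4-methylbenzoate (formed in the flask) | COC(=O)c1c(ONC(C)=O)cc(C)cc1Oc1c(I)cc(OC)cc1OCOC | intermediate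
19 | methyl 2-hydroxy-6-[2-iodo-4-methoxy-6-(methoxymethoxy)phenoxy]-4-methylbenzoate | COC(=O)c1c(O)cc(C)cc1Oc1c(I)cc(OC)cc1OCOC | intermediate
20 | methyl 2-[2-iodo-4-methoxy-6-(methoxymethoxy)phenoxy]-6-(methoxymethoxy)-4-methylbenzoate | COC(=O)c1c(OCOC)cc(C)cc1Oc1c(I)cc(OC)cc1OCOC | intermediate
21 | methyl 2-{2-[3-[2,6-bis(methoxymethoxy)-4-methylphenyl]-3-[4-methoxy-2-(methoxymethoxy)phenyl]cycloprop-1-en-1-yl]-4-methoxy-6-(methoxymethoxy)phenoxy}-6-(methoxymethoxy)-4-methylbenzoate (racemic) | COC(=O)c1c(OCOC)cc(C)cc1Oc1c(OCOC)cc(OC)cc1C1=CC1(c1ccc(OC)cc1OCOC)c1c(OCOC)cc(C)cc1OCOC | intermediate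
22 | methyl 2-{2-[3-[2,6-bis(methoxymethoxy)-4-methylphenyl]-6-methoxy-4-(methoxymethoxy)-1H-inden-2-yl]-4-methoxy-6-(methoxymethoxy)phenoxy}-6-(methoxymethoxy)-4-methylbenzoate | COC(=O)c1c(OCOC)cc(C)cc1Oc1c(OCOC)cc(OC)cc1C1=C(c2c(OCOC)cc(C)cc2OCOC)c2c(OCOC)cc(OC)cc2C1 | intermediate
23 | methyl 2-{2-[3-[2,6-bis(methoxymethoxy)-4-methylphenyl]-1-hydroperoxy-6-methoxy-4-(methoxymethoxy)-1H-inden-2-yl]-4-methoxy-6-(methoxymethoxy)phenoxy}-6-(methoxymethoxy)-4-methylbenzoate (racemic, formed in the flask) | COC(=O)c1c(OCOC)cc(C)cc1Oc1c(OCOC)cc(OC)cc1C1=C(c2c(OCOC)cc(C)cc2OCOC)c2c(OCOC)cc(OC)cc2C1OO | intermediate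
24 | methyl 2-{2-[3-[2,6-bis(methoxymethoxy)-4-methylphenyl]-6-methoxy-4-(methoxymethoxy)-1-oxo-1H-inden-2-yl]-4-methoxy-6-(methoxymethoxy)phenoxy}-6-(methoxymethoxy)-4-methylbenzoate | COC(=O)c1c(OCOC)cc(C)cc1Oc1c(OCOC)cc(OC)cc1C1=C(c2c(OCOC)cc(C)cc2OCOC)c2c(OCOC)cc(OC)cc2C1=O | intermediate
25 | ascomindone B, methyl 2-{2-[3-(2,6-dihydroxy-4-methylphenyl)-4-hydroxy-6-methoxy-1-oxo-1H-inden-2-yl]-6-hydroxy-4-methoxyphenoxy}-6-hydroxy-4-methylbenzoate | COC(=O)c1c(O)cc(C)cc1Oc1c(O)cc(OC)cc1C1=C(c2c(O)cc(C)cc2O)c2c(O)cc(OC)cc2C1=O | target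

**Step count and risks**
Total step count: 17. Longest linear sequence: 10 steps (steps 2, 3, 4, 5, 6, 7, 14, 15, 16, 17, or equally steps 8 to 17).

Most likely to fail:

1. Step 15. The ring opening may cleave the other σ-bond of the cyclopropene (the one to the aryl-bearing carbon), which would lead to a 1,3-diarylindene skeleton; the carbenoid may also be diverted by attack on an ether oxygen or by intermolecular reaction with the electron-rich rings. The fallback removes the regiochemical question by expanding the ring before the ring B aryl group is attached. It sets out from cyclopropene 10 (and uses iodide 20) and returns at indenone 24. The symmetrical cyclopropene 10 is treated with Rh2(OAc)4 in CH2Cl2; either σ-bond cleavage leads to the same vinylcarbenoid, which should close to 3-[2,6-bis(methoxymethoxy)-4-methylphenyl]-6-methoxy-4-(methoxymethoxy)-1H-indene F1. Autoxidation (O2, Cs2CO3, DMSO) should give 3-[2,6-bis(methoxymethoxy)-4-methylphenyl]-6-methoxy-4-(methoxymethoxy)-1H-inden-1-one F2. α-Iodination of the enone with I2 and pyridine in CH2Cl2 should give 3-[2,6-bis(methoxymethoxy)-4-methylphenyl]-2-iodo-6-methoxy-4-(methoxymethoxy)-1H-inden-1-one F3. Iodide 20 is converted by Miyaura borylation (bis(pinacolato)diboron, PdCl2(dppf), KOAc, dioxane, 80 °C) into methyl 2-(methoxymethoxy)-4-methyl-6-[4-methoxy-2-(methoxymethoxy)-6-(4,4,5,5-tetramethyl-1,3,2-dioxaborolan-2-yl)phenoxy]benzoate F4. Suzuki–Miyaura coupling of F3 with F4 (Pd(OAc)2, SPhos, K3PO4, toluene/H2O, 80 °C) should give 24.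

2. Step 14. Oxidative addition of the hindered, electron-rich iodide may be slow, the cyclopropene may open prematurely on palladium, or a second arylation may follow. The fallback replaces C–H arylation by cross-coupling of a preformed cyclopropenyl metal. It sets out from cyclopropene 10 and returns at arylcyclopropene 21. Deprotonation of 10 at the vinylic position (n-BuLi, THF, −78 °C) and trapping with Bu3SnCl should give tributyl{3-[2,6-bis(methoxymethoxy)-4-methylphenyl]-3-[4-methoxy-2-(methoxymethoxy)phenyl]cycloprop-1-en-1-yl}stannane F5. Stille coupling of F5 with 20 (Pd(PPh3)4, CuI, DMF, 40 °C) should give 21.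

3. Step 3. The hindered aryllithium may deprotonate the methyl ketone (enolisation) and not add to it, or the addition to the ortho-substituted, electron-rich ketone may stall. The fallback makes the same bond by cross-coupling. It sets out from ketone 2 and arene 4 and returns at diarylethene 7, leaving out carbinol 6. Ketone 2 is converted (KN(SiMe3)2, N-phenylbis(trifluoromethanesulfonimide), THF, −78 °C) into 1-[4-methoxy-2-(methoxymethoxy)phenyl]ethenyl trifluoromethanesulfonate F6. Arene 4 is lithiated as in step 3 and quenched with B(OMe)3, then water, to give [2,6-bis(methoxymethoxy)-4-methylphenyl]boronic acid F7. Suzuki–Miyaura coupling of F6 with F7 (Pd(OAc)2, SPhos, K3PO4, THF/H2O, 60 °C) should give 7.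

**Further compounds**
F1 | step 15 | 3-[2,6-bis(methoxymethoxy)-4-methylphenyl]-6-methoxy-4-(methoxymethoxy)-1H-indene | C1=C(c2c(OCOC)cc(C)cc2OCOC)c2c(OCOC)cc(OC)cc2C1
F2 | step 15 | 3-[2,6-bis(methoxymethoxy)-4-methylphenyl]-6-methoxy-4-(methoxymethoxy)-1H-inden-1-one | O=C1C=C(c2c(OCOC)cc(C)cc2OCOC)c2c(OCOC)cc(OC)cc21
F3 | step 15 | 3-[2,6-bis(methoxymethoxy)-4-methylphenyl]-2-iodo-6-methoxy-4-(methoxymethoxy)-1H-inden-1-one | O=C1C(I)=C(c2c(OCOC)cc(C)cc2OCOC)c2c(OCOC)cc(OC)cc21
F4 | step 15 | methyl 2-(methoxymethoxy)-4-methyl-6-[4-methoxy-2-(methoxymethoxy)-6-(4,4,5,5-tetramethyl-1,3,2-dioxaborolan-2-yl)phenoxy]benzoate | COC(=O)c1c(OCOC)cc(C)cc1Oc1c(B2OC(C)(C)C(C)(C)O2)cc(OC)cc1OCOC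
F5 | step 14 | tributyl{3-[2,6-bis(methoxymethoxy)-4-methylphenyl]-3-[4-methoxy-2-(methoxymethoxy)phenyl]cycloprop-1-en-1-yl}stannane | CCCC[Sn](CCCC)(CCCC)C1=CC1(c1ccc(OC)cc1OCOC)c1c(OCOC)cc(C)cc1OCOC
F6 | step 3 | 1-[4-methoxy-2-(methoxymethoxy)phenyl]ethenyl trifluoromethanesulfonate | C=C(OS(=O)(=O)C(F)(F)F)c1ccc(OC)cc1OCOC
F7 | step 3 | [2,6-bis(methoxymethoxy)-4-methylphenyl]boronic acid | OB(O)c1c(OCOC)cc(C)cc1OCOC
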